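All constants are those of an exercise; the flask was simulated.

The target in these flasks forms slowly through intermediate B and is eaten by the substrate standing beside it, so I reckoned how much of it could stand at the end of each run.

    gas ⇌ reagent, rate k1*(csat - [reagent]) (k1 = 0.30 s⁻¹, csat = 0.94 mM)
    substrate + reagent ⇌ intermediate A (K2 = 380 M⁻¹, k2 = 24 M⁻¹ s⁻¹)
    substrate → intermediate B (k3 = 0.021 s⁻¹)
    substrate + target → side product (k4 = 15 M⁻¹ s⁻¹)
    substrate → decomposition product (k5 = 1.6 × 10⁻⁴ s⁻¹)
    intermediate B → target (k6 = 0.029 s⁻¹)

the same everywhere: gas 0.94 mM (held); time 50 s
- Tuesday's: substrate 20 mM
- Monday's: substrate 40 mM
- Saturday's: substrate 80 mM

- in percentages every species weighs as the substrate in it: one side product counts as two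
- at the start none of reagent is dissolved
- "hardly changes" means that all values lie within two and a half points (for a concentration: within two and a half percent of the largest)
- run time (Tuesday's): 50 s

- share of target in all that became target or side product for Tuesday's, Monday's, Saturday's, in this order
- the course of these numbers from the first flask to the last (falls all the way / hardly changes / rises, then falls / rises all the way / falls, then rises)

At the charged substrate of Tuesday's flask, the target has a half-life of 2.3 s against eating, shorter than the 50 s of the run. So I took the target as a steady-state intermediate, its making balanced by its loss: k6[intermediate B] = k4[substrate][target]. That gives [target] = c*·[intermediate B]/[substrate], where c*, the break-even level, is the target concentration at which making and eating match with the two partners equal: 1.93 mM. It contains no charge, so when the ratio of the partners stays put, a larger flask holds the same millimolar of target and a smaller percentage.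

For the ratio, I let substrate fall by the step to intermediate B as if nothing else touched it, leaving 35.0%, with 30.3% as intermediate B. The ratio was 0.865, so I put the target at 1.67 mM in each flask. The remaining 34.7% had passed through to target, and what was eaten of it counts double as side product. That gave shares of 13.7%, 6.41% and 3.11%, falling all the way.

The weak link was the substrate, which also pays for each target eaten. Adding k6 times half the end ratio to its rate left 18.7%. I reforged Saturday's flask, where the substrate keeps the target's half-life at 3.09 s, shorter than the 12.4 s of Tuesday's flask. The ratio became 1.62 and the target 3.13 mM. With the substrate now paying, what had gone beyond intermediate B, 51.0%, was itself target plus doubled side product, so Saturday's share rose to 7.68%.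

The forecast gave 20%, 14% and 7%, falls all the way, holding that “more substrate means a larger fraction is lost”. The simulation gave 17.4%, 10.0% and 5.61%, falls all the way.

Saturday's end readings, 21.9% intermediate B over 13.9% substrate, put the balance c*·[intermediate B]/[substrate] at 3.04 mM of target, and Saturday's flask held 2.56 mM. Tuesday's readings give 2.47 mM against 1.75 mM held. From Tuesday's flask to Saturday's the target held rose 1.46 times, and the charge 4.00 times. Part of Saturday's low share is the time given: at 500 s, with substrate at 0%, the share rises from 5.61% to 14.9%.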